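**Retrosynthetic overview**

1. Feature (drimane numbering: ring A = C1–C5 and C10, ring B = C5–C10, C11 = CH2O carbon on C9, C12 = methyl on C8): the methyl-bearing quaternary C10 sits next to C5, which sits next to the gem-dimethyl C4. With C5 as a carbonyl carbon, ring A is therefore a 2,2,6-trimethylcyclohexanone whose α-quaternary centre is C10, and ring B is a cyclohexene annulated across the C5–C10 bond.
2. C11–O ester bond: target ⇒ (−)-drimenol + 3,4-bis(silyloxy)cinnamic acid made from caffeic acid.
3. C9–C11 bond: drimenol ⇒ 8-methyl-Δ8-7β-ol by a suprafacial [2,3]-Wittig–Still shift (carbon moves from O7 to C9, alkene moves to C7=C8). That alcohol ⇒ the ring B Δ5-7-one by C8 methylation, Li/NH3 reduction (trans C5–H), dehydrogenation and 1,2-reduction.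
4. Ring B (the only ring formed; ring A is bought): Δ5-7-one ⇒ 1,5-diketone by intramolecular aldol condensation forming C5–C6, then C5=C6.
5. C10: 1,5-diketone ⇒ (R)-2-allyl-2,6,6-trimethylcyclohexanone (allyl homologated to 3-oxobutyl) ⇒ allyl enol carbonate, by Pd-catalysed enantioselective decarboxylative allylation.

Key step: step 7

Assumption: the (R)-configured t-Bu-PHOX ligand is taken to deliver the (R)-allyl ketone, by analogy with the sense known for 2-alkyl-2-allylcyclohexanones; should the sense prove opposite, the (S)-ligand would be used with no other change.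

Remark: the allylation is expected to give high but not complete enantioselectivity; crystalline drimenol (22) is the planned point for recrystallisation to enantiopurity.

Remark: metal alkoxides that are only protonated on work-up are treated as the salt form of the numbered product and carry no number of their own.

**Route**

Step 1
Reactants: 1 2,2,6-trimethylcyclohexan-1-one; 2 allyl chloroformate
Product: 4 allyl 2,6,6-trimethylcyclohex-1-en-1-yl carbonate, via lithium enolate 3 (not isolated)
Conditions: LiN(SiMe3)2, THF, 0 °C; then 2, −78 °C → rt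
Reagents that add atoms: allyl chloroformate (2), C=CCOC(=O)Cl
Why: ketone 1 has a single α-hydrogen, so only one enolate can form, and this hindered tetrasubstituted lithium enolate is acylated on oxygen by the hard chloroformate (enol carbonate formation).

Step 2
Reactants: 4 allyl 2,6,6-trimethylcyclohex-1-en-1-yl carbonate
Product: 5 (R)-2-allyl-2,6,6-trimethylcyclohexan-1-one
Conditions: Pd2(dba)3 (2.5 mol %), (R)-t-Bu-PHOX (6.25 mol %), THF, 25 °C
Reagents that add atoms: none
Why: in this Tsuji-type decarboxylative asymmetric allylic alkylation, zerovalent palladium ionises the allyl carbonate, CO2 is lost, and the Pd(allyl)(PHOX) enolate forms the C10–allyl bond inside the chiral ligand pocket, so C10 is set as (R) by ligand control and the enolate exists only where the carbonate was.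

Step 3
Reactants: 5 (R)-2-allyl-2,6,6-trimethylcyclohexan-1-one
Product: 7 (R)-2-(3-hydroxypropyl)-2,6,6-trimethylcyclohexan-1-one, via B-alkyl-9-BBN adduct 6 (not isolated)
Conditions: 9-BBN, THF, 0 °C → rt; then NaOH, H2O2, H2O, 0 °C → rt
Reagents that add atoms: hydrogen peroxide, OO
Why: hydroboration–oxidation, in which 9-BBN adds anti-Markovnikov to the terminal alkene while the ketone between two quaternary carbons is too hindered to be reduced, and the C–B bond is then oxidised to the primary alcohol.

Step 4
Reactants: 7 (R)-2-(3-hydroxypropyl)-2,6,6-trimethylcyclohexan-1-one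
Product: 8 3-[(1R)-1,3,3-trimethyl-2-oxocyclohexyl]propanal
Conditions: Dess–Martin periodinane, CH2Cl2, rt
Reagents that add atoms: none
Why: Dess–Martin oxidation stops cleanly at the aldehyde, and the molecule has no epimerisable centre.

Step 5
Reactants: 8 3-[(1R)-1,3,3-trimethyl-2-oxocyclohexyl]propanal
Product: 9 (2R)-2-(3-hydroxybutyl)-2,6,6-trimethylcyclohexan-1-one (both carbinol epimers)
Conditions: MeMgBr, THF, −78 °C; NH4Cl (aq)
Reagents that add atoms: methylmagnesium bromide, C[Mg]Br
Why: Grignard addition at low temperature takes place only at the unhindered aldehyde because the ring ketone is flanked by two quaternary carbons, and the unselectively formed carbinol centre is erased in step 6.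

Step 6
Reactants: 9 (2R)-2-(3-hydroxybutyl)-2,6,6-trimethylcyclohexan-1-one
Product: 10 (R)-2,2,6-trimethyl-6-(3-oxobutyl)cyclohexan-1-one
Conditions: Dess–Martin periodinane, CH2Cl2, rt
Reagents that add atoms: none
Why: Dess–Martin oxidation of the secondary alcohol gives the methyl ketone under neutral conditions that cannot trigger a premature aldol or retro-Michael reaction.

Step 7
Reactants: 10 (R)-2,2,6-trimethyl-6-(3-oxobutyl)cyclohexan-1-one
Product: 12 (R)-4a,8,8-trimethyl-4,4a,5,6,7,8-hexahydronaphthalen-2(3H)-one, via ketol 11 (not isolated)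
Conditions: KOH (powdered), xylenes, 110 °C, Dean–Stark
Reagents that add atoms: none
Why: Hydroxide reversibly deprotonates the methyl ketone, the methyl-side enolate carbon (C6) adds to the C5 carbonyl to give ketol 11, and E1cB loss of water forms C5=C6, the removal of water and the conjugation of the enone pulling the equilibria to 12. The closest known reaction is the aldol half of a Robinson annulation, as used to close conjugated enones onto α,α,α′,α′-tetrasubstituted cyclohexanones obtained by enantioselective allylation. Ring B closes in a 6-(enolendo)-exo-trig mode, since C6 and C7 of the enolate both become ring atoms and the carbonyl oxygen of C5 stays outside the ring. No stereocentre is created, and C10 carries no hydrogen, so it cannot epimerise by enolisation. The step needs one regiochemical outcome and the substrate guarantees it: C5 has no α-hydrogen and can act only as the acceptor, and the alternative C8 enolate could close only a four-membered ring. The hot hydrocarbon medium with water removal is chosen so that condensation outruns retro-Michael cleavage of the C9–C10 bond, the one pathway that could erode C10.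

Step 8
Reactants: 12 (R)-4a,8,8-trimethyl-4,4a,5,6,7,8-hexahydronaphthalen-2(3H)-one
Product: 14 (4aR)-3,4a,8,8-tetramethyl-4,4a,5,6,7,8-hexahydronaphthalen-2(3H)-one (C3 epimers; C3 = drimane C8), via lithium dienolate 13 (not isolated)
Conditions: LiN(iPr)2, THF, −78 °C; MeI, −78 → −20 °C
Reagents that add atoms: iodomethane, CI
Why: both γ-carbons of the enone (C4 and C10) are quaternary, so the only acidic hydrogens are on C8, and the cross-conjugated enolate 13 is C-methylated there (enolate alkylation), the C8 configuration being irrelevant because C8 later becomes sp2.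

Step 9
Reactants: 14 (4aR)-3,4a,8,8-tetramethyl-4,4a,5,6,7,8-hexahydronaphthalen-2(3H)-one
Product: 16 (4aR,8aS)-3,4a,8,8-tetramethyloctahydronaphthalen-2(1H)-one (C3 epimers), via lithium enolate 15 (not isolated)
Conditions: Li, NH3 (l), THF, t-BuOH (1 equiv), −78 → −33 °C; NH4Cl
Reagents that add atoms: none
Why: in this dissolving-metal conjugate reduction the β-carbanion at C5 is protonated axially on the α face, anti to the C10 methyl, which sets the trans ring fusion (5α-H), and one equivalent of alcohol holds the product as enolate 15 until the quench.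

Step 10
Reactants: 16 (4aR,8aS)-3,4a,8,8-tetramethyloctahydronaphthalen-2(1H)-one
Product: 17 trimethyl{[(4aR,8aS)-3,4a,8,8-tetramethyl-1,4,4a,5,6,7,8,8a-octahydronaphthalen-2-yl]oxy}silane
Conditions: Me3SiCl, NaI, Et3N, MeCN, rt
Reagents that add atoms: chlorotrimethylsilane, C[Si](C)(C)Cl
Why: equilibrating silylation with Me3SiI made in the flask gives the more substituted C7=C8 enol ether (thermodynamic silyl enol ether formation), helped by the general reluctance of trans-fused decalones to enolise toward the carbon next to the ring fusion (C6).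

Step 11
Reactants: 17 trimethyl{[(4aR,8aS)-3,4a,8,8-tetramethyl-1,4,4a,5,6,7,8,8a-octahydronaphthalen-2-yl]oxy}silane
Product: 18 (4aR,8aS)-3,4a,8,8-tetramethyl-4a,5,6,7,8,8a-hexahydronaphthalen-2(1H)-one
Conditions: Pd(OAc)2 (10 mol %), O2 (1 atm), DMSO, 40 °C
Reagents that add atoms: none
Why: Saegusa–Ito oxidation, in which the divalent palladium enolate formed at C8 undergoes β-hydride elimination toward C9 to give the conjugated endocyclic Δ8-7-one while O2 reoxidises zerovalent palladium; any minor C6=C7 enol ether would only return enone 14, which can be recycled.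

Step 12
Reactants: 18 (4aR,8aS)-3,4a,8,8-tetramethyl-4a,5,6,7,8,8a-hexahydronaphthalen-2(1H)-one
Product: 19 (2S,4aR,8aS)-3,4a,8,8-tetramethyl-1,2,4a,5,6,7,8,8a-octahydronaphthalen-2-ol (7β-alcohol in drimane numbering)
Conditions: NaBH4, CeCl3·7H2O, MeOH, −78 → 0 °C
Reagents that add atoms: none
Why: Luche 1,2-reduction, in which hydride adds axially to C7 from the α face (anti to the axial C6–H and meeting only the axial C5–H), giving the pseudo-equatorial 7β-alcohol.

Step 13
Reactants: 19 (2S,4aR,8aS)-3,4a,8,8-tetramethyl-1,2,4a,5,6,7,8,8a-octahydronaphthalen-2-ol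
Product: 20 tributyl({[(2S,4aR,8aS)-3,4a,8,8-tetramethyl-1,2,4a,5,6,7,8,8a-octahydronaphthalen-2-yl]oxy}methyl)stannane
Conditions: KH, THF, 0 °C; Bu3SnCH2I, 18-crown-6 (cat.), 0 °C → rt
Reagents that add atoms: (iodomethyl)tributylstannane, CCCC[Sn](CCCC)(CCCC)CI
Why: Williamson etherification of the potassium alkoxide with the reactive primary iodide leaves every stereocentre untouched.

Step 14
Reactants: 20 tributyl({[(2S,4aR,8aS)-3,4a,8,8-tetramethyl-1,2,4a,5,6,7,8,8a-octahydronaphthalen-2-yl]oxy}methyl)stannane
Product: 22 (−)-drimenol [(1S,4aS,8aS)-2,5,5,8a-tetramethyl-1,4,4a,5,6,7,8,8a-octahydronaphthalen-1-yl]methanol, via lithiomethyl ether 21 (not isolated)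
Conditions: n-BuLi, THF, −78 °C; NH4Cl (aq)
Reagents that add atoms: none
Why: tin–lithium exchange gives the α-alkoxymethyllithium 21, which undergoes the [2,3]-Wittig–Still rearrangement suprafacially, so C11 is delivered from the 7β-oxygen to the β face of C9 as the alkene moves to C7=C8, setting C9 (S, 9α-H) by 1,3-chirality transfer.

Step 15
Reactants: 23 caffeic acid
Product: 25 (E)-3-[3,4-bis(tert-butyldimethylsilyloxy)phenyl]prop-2-enoic acid, via tris-silyl compound 24 (not isolated)
Conditions: t-BuMe2SiCl (3.3 equiv), imidazole, DMF, rt; then AcOH, THF, H2O, rt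
Reagents that add atoms: tert-butyl(chloro)dimethylsilane, CC(C)(C)[Si](C)(C)Cl
Why: exhaustive silylation followed by mild aqueous acid hydrolyses only the far more labile silyl ester and keeps both aryl silyl ethers (silyl protection of the catechol).

Step 16
Reactants: 22 (−)-drimenol; 25 (E)-3-[3,4-bis(tert-butyldimethylsilyloxy)phenyl]prop-2-enoic acid
Product: 26 drimenyl (E)-3-[3,4-bis(tert-butyldimethylsilyloxy)phenyl]prop-2-enoate
Conditions: EDC·HCl, DMAP, CH2Cl2, 0 °C → rt
Reagents that add atoms: none
Why: Steglich esterification through the O-acylisourea and the acylpyridinium acylates the only free hydroxyl, the primary alcohol of 22, under conditions that leave the trisubstituted ring alkene and the E-cinnamate geometry untouched.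

Step 17
Reactants: 26 drimenyl (E)-3-[3,4-bis(tert-butyldimethylsilyloxy)phenyl]prop-2-enoate
Product: 27 drimenyl caffeate (target), [(1S,4aS,8aS)-2,5,5,8a-tetramethyl-1,4,4a,5,6,7,8,8a-octahydronaphthalen-1-yl]methyl (E)-3-(3,4-dihydroxyphenyl)prop-2-enoate
Conditions: Bu4NF, AcOH, THF, 0 °C
Reagents that add atoms: none
Why: fluoride cleaves the two aryl Si–O bonds (desilylation) while acetic acid buffers the phenoxides, so the ester, the E-alkene, the ring alkene and the oxidation-prone catechol all survive.

**Compound list**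

1 | 2,2,6-trimethylcyclohexan-1-one (racemic; its stereocentre is erased in step 1) | CC1CCCC(C)(C)C1=O | starting material
2 | allyl chloroformate | C=CCOC(=O)Cl | starting material
3 | lithium 2,6,6-trimethylcyclohex-1-en-1-olate | [Li]OC1=C(C)CCCC1(C)C | intermediate (not isolated)
4 | allyl 2,6,6-trimethylcyclohex-1-en-1-yl carbonate | C=CCOC(=O)OC1=C(C)CCCC1(C)C | intermediate
5 | (R)-2-allyl-2,6,6-trimethylcyclohexan-1-one | C=CC[C@@]1(C)CCCC(C)(C)C1=O | intermediate
6 | 9-[3-(1,3,3-trimethyl-2-oxocyclohexyl)propyl]-9-borabicyclo[3.3.1]nonane, quaternary centre as in 5 | C1CCC2CCCC1B2CCC[C@@]1(C)CCCC(C)(C)C1=O | intermediate (not isolated)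
7 | (R)-2-(3-hydroxypropyl)-2,6,6-trimethylcyclohexan-1-one | OCCC[C@@]1(C)CCCC(C)(C)C1=O | intermediate
8 | 3-[(1R)-1,3,3-trimethyl-2-oxocyclohexyl]propanal | O=CCC[C@@]1(C)CCCC(C)(C)C1=O | intermediate
9 | (2R)-2-(3-hydroxybutyl)-2,6,6-trimethylcyclohexan-1-one (carbinol epimers) | CC(O)CC[C@@]1(C)CCCC(C)(C)C1=O | intermediate
10 | (R)-2,2,6-trimethyl-6-(3-oxobutyl)cyclohexan-1-one | CC(=O)CC[C@@]1(C)CCCC(C)(C)C1=O | intermediate
11 | (4aR)-8a-hydroxy-4a,8,8-trimethyloctahydronaphthalen-2(1H)-one (either epimer at the carbinol carbon) | O=C1CC2(O)C(C)(C)CCC[C@]2(C)CC1 | intermediate (not isolated)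
12 | (R)-4a,8,8-trimethyl-4,4a,5,6,7,8-hexahydronaphthalen-2(3H)-one | O=C1C=C2C(C)(C)CCC[C@]2(C)CC1 | intermediate
13 | lithium cross-conjugated dienolate of 12 (O–C7=C8, C5=C6) | [Li]OC1=CC[C@@]2(C)CCCC(C)(C)C2=C1 | intermediate (not isolated)
14 | (4aR)-3,4a,8,8-tetramethyl-4,4a,5,6,7,8-hexahydronaphthalen-2(3H)-one (C3 epimers) | O=C1C=C2C(C)(C)CCC[C@]2(C)CC1C | intermediate
15 | lithium enolate from conjugate reduction of 14 (O–C7=C6, trans 5α-H) | CC1C(O[Li])=C[C@H]2C(C)(C)CCC[C@]2(C)C1 | intermediate (not isolated)
16 | (4aR,8aS)-3,4a,8,8-tetramethyloctahydronaphthalen-2(1H)-one (C3 epimers) | CC1C(=O)C[C@H]2C(C)(C)CCC[C@]2(C)C1 | intermediate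
17 | trimethyl{[(4aR,8aS)-3,4a,8,8-tetramethyl-1,4,4a,5,6,7,8,8a-octahydronaphthalen-2-yl]oxy}silane | CC1=C(O[Si](C)(C)C)C[C@H]2C(C)(C)CCC[C@]2(C)C1 | intermediate
18 | (4aR,8aS)-3,4a,8,8-tetramethyl-4a,5,6,7,8,8a-hexahydronaphthalen-2(1H)-one | CC1=C[C@@]2(C)CCCC(C)(C)[C@@H]2CC1=O | intermediate
19 | (2S,4aR,8aS)-3,4a,8,8-tetramethyl-1,2,4a,5,6,7,8,8a-octahydronaphthalen-2-ol | CC1=C[C@@]2(C)CCCC(C)(C)[C@@H]2C[C@@H]1O | intermediate
20 | tributyl({[(2S,4aR,8aS)-3,4a,8,8-tetramethyl-1,2,4a,5,6,7,8,8a-octahydronaphthalen-2-yl]oxy}methyl)stannane | CC1=C[C@@]2(C)CCCC(C)(C)[C@@H]2C[C@@H]1OC[Sn](CCCC)(CCCC)CCCC | intermediate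
21 | lithiomethyl ether of 19 | CC1=C[C@@]2(C)CCCC(C)(C)[C@@H]2C[C@@H]1OC[Li] | intermediate (not isolated)
22 | (−)-drimenol, [(1S,4aS,8aS)-2,5,5,8a-tetramethyl-1,4,4a,5,6,7,8,8a-octahydronaphthalen-1-yl]methanol | CC1=CC[C@H]2C(C)(C)CCC[C@]2(C)[C@H]1CO | intermediate
23 | caffeic acid | OC(=O)/C=C/c1ccc(O)c(O)c1 | starting material
24 | tert-butyldimethylsilyl (E)-3-[3,4-bis(tert-butyldimethylsilyloxy)phenyl]prop-2-enoate | CC(C)(C)[Si](C)(C)OC(=O)/C=C/c1ccc(O[Si](C)(C)C(C)(C)C)c(O[Si](C)(C)C(C)(C)C)c1 | intermediate (not isolated)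
25 | (E)-3-[3,4-bis(tert-butyldimethylsilyloxy)phenyl]prop-2-enoic acid | OC(=O)/C=C/c1ccc(O[Si](C)(C)C(C)(C)C)c(O[Si](C)(C)C(C)(C)C)c1 | intermediate
26 | drimenyl (E)-3-[3,4-bis(tert-butyldimethylsilyloxy)phenyl]prop-2-enoate | CC1=CC[C@H]2C(C)(C)CCC[C@]2(C)[C@H]1COC(=O)/C=C/c1ccc(O[Si](C)(C)C(C)(C)C)c(O[Si](C)(C)C(C)(C)C)c1 | intermediate
27 | drimenyl caffeate, [(1S,4aS,8aS)-2,5,5,8a-tetramethyl-1,4,4a,5,6,7,8,8a-octahydronaphthalen-1-yl]methyl (E)-3-(3,4-dihydroxyphenyl)prop-2-enoate | CC1=CC[C@H]2C(C)(C)CCC[C@]2(C)[C@H]1COC(=O)/C=C/c1ccc(O)c(O)c1 | target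

**Step count**

Total: 17 steps. Longest linear sequence: 16 steps (steps 1–14, 16 and 17); step 15 is a one-step side branch.

**Steps most likely to fail, with fallbacks**

Step 14. The C7–O bond of 20 is pseudo-equatorial in the trans-fused half-chair, so it overlaps poorly with the alkene π system at −78 °C. The carbanion may then undergo [1,2]-shift or simple protonation instead of the [2,3]-shift, and delivery to C9 next to the quaternary C10 is sterically demanding. The fallback sets out from 19 and delivers the carbon thermally and without a carbanion. Heating 19 with N,N-dimethylformamide dimethyl acetal in xylene (140–160 °C) exchanges the alcohol into the amide acetal. Loss of methanol and a suprafacial [2,3]-sigmatropic shift of the resulting alkoxy(amino)carbene then give the β,γ-unsaturated amide (1S,4aS,8aS)-N,N,2,5,5,8a-hexamethyl-1,4,4a,5,6,7,8,8a-octahydronaphthalene-1-carboxamide F3, with the same 7β → 9β transfer. Reduction of this hindered tertiary amide with LiNH2BH3 (from BH3·NH3 and LiN(iPr)2) in THF then gives the primary alcohol, and the route is rejoined at 22.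

Step 7. Addition to the C5 carbonyl, which lies between two quaternary carbons, may be slow. Retro-Michael fragmentation of the C9–C10 bond from the C8 enolate could then compete, losing material and, on re-addition, eroding the enantiomeric purity at C10. The fallback sets out from 10 and avoids equilibrating base. Kinetic deprotonation of the methyl group with LiN(iPr)2 at −78 °C and trapping with Me3SiCl give the methyl-side enol ether (6R)-2,2,6-trimethyl-6-{3-[(trimethylsilyl)oxy]but-3-en-1-yl}cyclohexan-1-one F1. Any internal enol ether formed alongside cannot cyclise and returns 10 on work-up. TiCl4 in CH2Cl2 at −78 °C then closes ring B by an intramolecular Mukaiyama aldol addition to the Lewis-acid-activated C5 carbonyl, giving ketol 11, now isolated. Acid dehydration (TsOH, benzene, reflux) gives the enone, and the route is rejoined at 12.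

Step 10. Silylation may fail to reach the thermodynamic preference, so that some C6=C7 enol ether forms and step 11 regenerates enone 14 instead of the Δ8-7-one. The fallback sets out from 16 and replaces the enol ether and palladium pair by halogenation and elimination. SO2Cl2 in CH2Cl2 chlorinates the more substituted α-carbon through the acid-catalysed enol, giving (4aR,8aS)-3-chloro-3,4a,8,8-tetramethyloctahydronaphthalen-2(1H)-one F2. Dehydrochlorination with LiCl in DMF at 120 °C, where any exocyclic alkene isomerises into conjugation in the ring, gives the Δ8-7-one, and the route is rejoined at 18 with step 11 bypassed.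

**Further compounds**

F1 | step 7 | (6R)-2,2,6-trimethyl-6-{3-[(trimethylsilyl)oxy]but-3-en-1-yl}cyclohexan-1-one | C=C(O[Si](C)(C)C)CC[C@@]1(C)CCCC(C)(C)C1=O
F2 | step 10 | (4aR,8aS)-3-chloro-3,4a,8,8-tetramethyloctahydronaphthalen-2(1H)-one (C3 epimers) | CC1(Cl)C(=O)C[C@H]2C(C)(C)CCC[C@]2(C)C1
F3 | step 14 | (1S,4aS,8aS)-N,N,2,5,5,8a-hexamethyl-1,4,4a,5,6,7,8,8a-octahydronaphthalene-1-carboxamide | CC1=CC[C@H]2C(C)(C)CCC[C@]2(C)[C@H]1C(=O)N(C)C
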